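Time sorts this flask into rungs, fastest first. On the lowest rung are the forms the catalyst passes through. The catalyst is 0.2 mol% of the charge, less than the scatter of 1 percentage point, so they cannot show, and at 40.0 s the grey run reads 14.2% target plus 83.9% starting material.

- grey: starting material 5 mM; second substrate 2 equiv; free catalyst 0.2 mol%; run made earlier
- flask: starting material 5.0 mM; second substrate 1.00 equiv; free catalyst 0.2 mol%; time 6.0 min

grey run (percent of the starting material charged)

| time / s | target / % | starting material / % |
|---|---|---|
| 10.0 | 4.9 | 95.9 |
| 12.0 | 5.3 | 94.9 |
| 20.0 | 8.6 | 93.1 |
| 40.0 | 14.2 | 83.9 |

(scatter of a reading: 1 percentage point)

* target present at 6.0 min, in percent of the starting material charged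
* starting material present at 6.0 min, in percent of the starting material charged

On the next rung, we read the grey run's loss of starting material as a pseudo-first-order decay and freeze the rate per catalyst. Call it κ, the first-order rate constant of starting material divided by the catalyst concentration charged, c: from the last reading κ is 0.439 /mM/s. The flask has the same c, so κ gives it a half-life of 2.63 min. On the top rung stands the asked 6.0 min, far beyond the last reading, and one run at one charge cannot test the second substrate, so we leave it out. Our reckoning, a = exp(−κct) for the share a left, gives the flask 20.6% starting material and 79.4% target.

The forecast says 42% target and 58% starting material, taking the reaction as first order in the second substrate while calling that order untested, “so the range is wide”; we differ.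

The flask gives 87.8% target and 12.2% starting material.

    catalyst intermediate A → free catalyst + target (k = 93.3 /s)
    catalyst intermediate B → free catalyst + second product (k = 8.95 /s)
    catalyst intermediate B → spent catalyst (k = 0.00903 /s)
    starting material + free catalyst ⇌ catalyst intermediate A (K = 123 /M, k = 1270 /M/s)
    second substrate + free catalyst ⇌ catalyst intermediate B (K = 465 /M, k = 2230 /M/s)

Read backwards, that is a κ of 0.585 /mM/s, though 46.9% of the catalyst is spent by then. At the flask's start, second substrate takes free catalyst 1.8 times as fast as starting material, forward steps alone, and the grey recipe, with twice the equivalents, carried on to 6.0 min holds 34.4% starting material against this flask's 12.2%. In a neighbour flask with 0.08 mol% of free catalyst, κ gives 53.2% starting material; that neighbour holds 55.3%.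

(The data are calculated for an exercise; noise was put on by code.)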